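**Plan**

Locants: ring C1 (C=O), C2=C3(Me), C4 (OAc), C5–C6 (oxirane). C6 carries the chain C1′–C12′. "Farnesyl" means (2E,6E)-3,7,11-trimethyldodeca-2,6,10-trien-1-yl.
Cuts: C12′–OH; the C2=C3 π bond and a helper ester on C2; then, in one retro-Darzens step, ring bond C5–C6 together with the oxirane bond C6–O; then C4–OAc, C2–C3 (retro-Michael), C6–Cl and C6–C1′.
Forward: the chain is joined first by γ-alkylation of allyl acetoacetate. The acyclic array C6–C1–C2 + C3–C4–C5 is completed with crotonaldehyde, and carbocycle and oxirane arise together in step 5. C2=C3 and C12′–OH come last, and no arene, quinone or epoxidising agent is used.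
Enabling feature: the C1 ketone and C5–C6 oxirane of the 7-oxabicyclo[4.1.0]heptenone form a Darzens retron. The fully substituted C6 is an α-chloro-enolate carbon and C5–O is an aldehyde. C4–OAc lies α to that aldehyde and is therefore epimerisable.
Stereochemistry: one catalytic event (iminium Michael addition) sets a helper centre at C3. In step 5 it steers a chair aldol in which the mixtures at C2, C4 and C6 converge on 4R,5R,6R. C3 is then erased by dehydrogenation.

Key step: step 5

Assumption: N-methyl-O-acetylhydroxylamine hydrochloride is treated as a stock reagent, made in the known way from N-Boc-N-methylhydroxylamine (AcCl, then HCl), and is not counted as a step.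

Step 1
Reactants: 1 allyl acetoacetate; 2 (2E,6E)-farnesyl bromide
Product: 3 allyl (6E,10E)-7,11,15-trimethyl-3-oxohexadeca-6,10,14-trienoate
Conditions: LDA (2.1 equiv), THF, 0 °C; 2, 0 °C to rt; aqueous quench
Reagents that add atoms: none
Why: In this β-keto ester dianion (Weiler) alkylation the dianion reacts only at its terminal γ-carbanion, and SN2 attack on the primary allylic bromide keeps both E-alkenes, so the chain (C1′) is bonded to the future C6 with no regiochemical ambiguity.

Step 2
Reactants: 3 allyl (6E,10E)-7,11,15-trimethyl-3-oxohexadeca-6,10,14-trienoate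
Product: 4 allyl (6E,10E)-4-chloro-7,11,15-trimethyl-3-oxohexadeca-6,10,14-trienoate (racemic at C4)
Conditions: LDA (2.1 equiv), THF, –78 °C; cannulated into C2Cl6, THF, –78 °C; aqueous quench
Reagents that add atoms: hexachloroethane ClC(Cl)(Cl)C(Cl)(Cl)Cl
Why: This is electrophilic trapping of a β-keto ester dianion, in which the more nucleophilic γ-carbanion takes Cl+ from hexachloroethane while the alkenes stay untouched, and the racemic C–Cl centre (future C6) is harmless because it is planarised again in step 5.

Step 3
Reactants: 4 allyl (6E,10E)-4-chloro-7,11,15-trimethyl-3-oxohexadeca-6,10,14-trienoate; 5 (E)-crotonaldehyde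
Product: 6 allyl (6E,10E)-4-chloro-7,11,15-trimethyl-3-oxo-2-[(2R)-4-oxobutan-2-yl]hexadeca-6,10,14-trienoate (mixture at C2 and C4)
Conditions: (S)-2-[diphenyl(trimethylsilyloxy)methyl]pyrrolidine (10 mol %), PhCO2H (10 mol %), toluene, 0 °C, no added base
Reagents that add atoms: none
Why: In this diarylprolinol silyl ether iminium-catalysed Michael addition of a β-keto ester to an enal, the silyloxydiphenylmethyl group of the (S)-catalyst blocks one face of the E-iminium ion, so bond C2–C3 should form with R configuration at the methyl-bearing carbon (future C3), while the epimers at the two acidic centres are immaterial.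

Step 4
Reactants: 6 allyl (6E,10E)-4-chloro-7,11,15-trimethyl-3-oxo-2-[(2R)-4-oxobutan-2-yl]hexadeca-6,10,14-trienoate
Product: 7 allyl (6E,10E)-2-[(2S)-3-acetoxy-4-oxobutan-2-yl]-4-chloro-7,11,15-trimethyl-3-oxohexadeca-6,10,14-trienoate (mixture at C2, C4 and the acetoxy carbon)
Conditions: MeNHOAc·HCl (1.1 equiv), DMSO, rt
Reagents that add atoms: N-methyl-O-acetylhydroxylamine hydrochloride CNOC(C)=O.Cl
Why: In this α-acyloxylation of an aldehyde with an N-alkyl-O-acylhydroxylamine salt, condensation at the most reactive carbonyl, [3,3]-shift of the N-vinyl-O-acetylhydroxylamine and hydrolysis place OAc on the future C4 without any oxidant that could touch the trisubstituted alkenes, and both C4 epimers form and both are used.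

Step 5
Reactants: 7 allyl (6E,10E)-2-[(2S)-3-acetoxy-4-oxobutan-2-yl]-4-chloro-7,11,15-trimethyl-3-oxohexadeca-6,10,14-trienoate
Product: 9 allyl (3S,4R,5R,6R)-4-acetoxy-5,6-epoxy-6-farnesyl-3-methyl-1-oxocyclohexane-2-carboxylate (C2 not defined), via aldol chlorohydrin 8 (not isolated)
Conditions: K2CO3 (1.1 equiv), DMF, 0 °C to rt
Reagents that add atoms: none
Why: Carbonate reversibly enolises 7 at C2, C4 and C6; the C6 α-chloro enolate adds to the C5 aldehyde (6-(enolendo)-exo-trig aldol, closes the carbocycle) and the C5 alkoxide of 8 displaces the now tertiary, ketone-activated C6 chloride (3-exo-tet, closes the oxirane), which is an intramolecular Darzens condensation. The closest known reaction type is the one-pot Michael/aldol/SN2 annulation of γ-chloro-β-keto esters with enals to epoxycyclohexanones, and only the substituent on the chlorinated carbon and the acetoxy group next to the aldehyde differ here. Only the aldolate with C5–O and C6–Cl trans-diaxial can close, and in the chair that keeps the fixed C3 methyl equatorial this places C5–O axial on the face opposite to the methyl group, which fixes C5 (R) and, after inversion, C6 (R). In that chair an axial C4–OAc would be 1,3-diaxial to the C6–Cl bond, so the equatorial C4 epimer (OAc on the oxirane face, 4R) should react while the other epimer is fed in through the aldehyde enolate. Because the aldol addition and all enolisations are reversible and oxirane closure is not, the eight-isomer mixture should be funnelled into one ring diastereomer, with C2 staying epimerisable until it is removed. The step needs attack from C6 rather than C2, which ring size secures (C2 would give a cyclobutanol), and a base too weak to deprotonate C4–H of the product.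

Step 6
Reactants: 9 allyl (3S,4R,5R,6R)-4-acetoxy-5,6-epoxy-6-farnesyl-3-methyl-1-oxocyclohexane-2-carboxylate
Product: 11 (3S,4R,5R,6R)-4-acetoxy-5,6-epoxy-6-farnesyl-3-methylcyclohexanone, via β-keto acid 10 (not isolated)
Conditions: Pd(PPh3)4 (5 mol %), morpholine (1.5 equiv), THF, rt
Reagents that add atoms: none
Why: In this Tsuji–Trost-type deallylation, Pd(0) ionises only the allyl ester (the C4 acetate is not allylic at this stage), morpholine takes the allyl group and the β-keto acid loses CO2 at room temperature, so C2 becomes CH2 and no stereocentre is touched.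

Step 7
Reactants: 11 (3S,4R,5R,6R)-4-acetoxy-5,6-epoxy-6-farnesyl-3-methylcyclohexanone
Product: 12 (4R,5R,6R)-4-acetoxy-5,6-epoxy-6-farnesyl-3-methylcyclohex-2-enone
Conditions: LiHMDS (1.05 equiv), THF, –78 °C; then PhS(Cl)=N-t-Bu, –78 °C
Reagents that add atoms: none
Why: In this Mukaiyama one-pot dehydrogenation C2 is the only enolisable position (C6 is quaternary), the enolate is sulfenylated at C2 and the sulfilimine nitrogen removes C3–H in a syn-elimination, which installs C2=C3 and erases the helper stereocentre without metal or peroxide.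

Step 8
Reactants: 12 (4R,5R,6R)-4-acetoxy-5,6-epoxy-6-farnesyl-3-methylcyclohex-2-enone
Product: 13 yanuthone L, (4R,5R,6R)-4-acetoxy-5,6-epoxy-6-[(2E,6E,10E)-12-hydroxy-3,7,11-trimethyldodeca-2,6,10-trienyl]-3-methylcyclohex-2-enone
Conditions: SeO2 (cat.), t-BuOOH, salicylic acid (cat.), CH2Cl2, 0 °C to rt, stopped at partial conversion
Reagents that add atoms: tert-butyl hydroperoxide CC(C)(C)OO (terminal oxygen source); selenium dioxide O=[Se]=O (oxygen carrier)
Why: In this catalytic SeO2 (Riley-type) allylic hydroxylation the ene/[2,3] sequence selects the most accessible, electron-rich terminal trisubstituted alkene and its E-methyl group, as is general for farnesyl derivatives, while the enone alkene is too electron-poor to react.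

**Compound list**

1 | allyl acetoacetate | C=CCOC(=O)CC(C)=O | starting material
2 | (2E,6E)-farnesyl bromide | BrC/C=C(\C)CC/C=C(\C)CCC=C(C)C | starting material
3 | allyl (6E,10E)-7,11,15-trimethyl-3-oxohexadeca-6,10,14-trienoate | C=CCOC(=O)CC(=O)CC/C=C(\C)CC/C=C(\C)CCC=C(C)C | intermediate
4 | allyl (6E,10E)-4-chloro-7,11,15-trimethyl-3-oxohexadeca-6,10,14-trienoate | C=CCOC(=O)CC(=O)C(Cl)C/C=C(\C)CC/C=C(\C)CCC=C(C)C | intermediate
5 | (E)-crotonaldehyde | C/C=C/C=O | starting material
6 | allyl (6E,10E)-4-chloro-7,11,15-trimethyl-3-oxo-2-[(2R)-4-oxobutan-2-yl]hexadeca-6,10,14-trienoate | C=CCOC(=O)C([C@H](C)CC=O)C(=O)C(Cl)C/C=C(\C)CC/C=C(\C)CCC=C(C)C | intermediate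
7 | allyl (6E,10E)-2-[(2S)-3-acetoxy-4-oxobutan-2-yl]-4-chloro-7,11,15-trimethyl-3-oxohexadeca-6,10,14-trienoate | C=CCOC(=O)C([C@H](C)C(OC(C)=O)C=O)C(=O)C(Cl)C/C=C(\C)CC/C=C(\C)CCC=C(C)C | intermediate
8 | allyl (3S,4R,5R,6S)-4-acetoxy-6-chloro-6-farnesyl-5-hydroxy-3-methyl-1-oxocyclohexane-2-carboxylate | CC(=O)O[C@@H]1[C@@H](C)C(C(=O)OCC=C)C(=O)[C@](Cl)(C/C=C(\C)CC/C=C(\C)CCC=C(C)C)[C@@H]1O | intermediate
9 | allyl (3S,4R,5R,6R)-4-acetoxy-5,6-epoxy-6-farnesyl-3-methyl-1-oxocyclohexane-2-carboxylate | CC(=O)O[C@@H]1[C@@H](C)C(C(=O)OCC=C)C(=O)[C@]2(C/C=C(\C)CC/C=C(\C)CCC=C(C)C)O[C@H]12 | intermediate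
10 | (3S,4R,5R,6R)-4-acetoxy-5,6-epoxy-6-farnesyl-3-methyl-1-oxocyclohexane-2-carboxylic acid | CC(=O)O[C@@H]1[C@@H](C)C(C(=O)O)C(=O)[C@]2(C/C=C(\C)CC/C=C(\C)CCC=C(C)C)O[C@H]12 | intermediate
11 | (3S,4R,5R,6R)-4-acetoxy-5,6-epoxy-6-farnesyl-3-methylcyclohexanone | CC(=O)O[C@@H]1[C@@H](C)CC(=O)[C@]2(C/C=C(\C)CC/C=C(\C)CCC=C(C)C)O[C@H]12 | intermediate
12 | (4R,5R,6R)-4-acetoxy-5,6-epoxy-6-farnesyl-3-methylcyclohex-2-enone | CC(=O)O[C@@H]1C(C)=CC(=O)[C@]2(C/C=C(\C)CC/C=C(\C)CCC=C(C)C)O[C@H]12 | intermediate
13 | yanuthone L | CC(=O)O[C@@H]1C(C)=CC(=O)[C@]2(C/C=C(\C)CC/C=C(\C)CC/C=C(\C)CO)O[C@H]12 | target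

Total step count: 8. Longest linear sequence: 8.

**Steps most likely to fail**

Step 5 is the riskiest.
- **What may go wrong:** The acetyl group may migrate from O4 to the C5 alkoxide. The C3 information may erode by retro-Michael cleavage through the acidic C4–H. Closure at the tertiary chloride may be too slow to compete with Favorskii-type contraction.

Step 4 comes next.
- **What may go wrong:** The hydroxylamine may condense with the β-keto ester instead of the aldehyde. Alternatively, 6 may undergo premature aldol closure before the oxygen is in place.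
- **Fallback:** It sets out from 6 and returns at 7, and delivers oxygen to a catalytic enamine instead of by sigmatropic shift. Pyrrolidine-catalysed α-hydroxylation with 2-(phenylsulfonyl)-3-phenyloxaziridine in THF gives allyl (6E,10E)-4-chloro-2-[(2S)-3-hydroxy-4-oxobutan-2-yl]-7,11,15-trimethyl-3-oxohexadeca-6,10,14-trienoate F1. This is acetylated in the same flask (Ac2O, pyridine) to 7.

Step 2 is third.
- **What may go wrong:** Proton exchange between dianion and product may lead to chlorination at C2 or twice at C4. The chloro enolate may also O-cyclise to a furanone.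
- **Fallback:** It sets out from 2 and returns at 4, and installs the C–Cl bond before the β-keto ester exists.
  - Dimethyl chloromalonate (NaH, THF) is alkylated with 2 to dimethyl 2-chloro-2-farnesylmalonate F2.
  - Krapcho dealkoxycarbonylation (LiCl, wet DMSO, heat) gives methyl (4E,8E)-2-chloro-5,9,13-trimethyltetradeca-4,8,12-trienoate F3.
  - Crossed Claisen condensation with the lithium enolate of allyl acetate (LDA, THF, –78 °C) gives 4.

**Further compounds**

F1 | step 4 | allyl (6E,10E)-4-chloro-2-[(2S)-3-hydroxy-4-oxobutan-2-yl]-7,11,15-trimethyl-3-oxohexadeca-6,10,14-trienoate | C=CCOC(=O)C([C@H](C)C(O)C=O)C(=O)C(Cl)C/C=C(\C)CC/C=C(\C)CCC=C(C)C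
F2 | step 2 | dimethyl 2-chloro-2-farnesylmalonate | COC(=O)C(Cl)(C/C=C(\C)CC/C=C(\C)CCC=C(C)C)C(=O)OC
F3 | step 2 | methyl (4E,8E)-2-chloro-5,9,13-trimethyltetradeca-4,8,12-trienoate | COC(=O)C(Cl)C/C=C(\C)CC/C=C(\C)CCC=C(C)C
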